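**Strategy.** The route rests on the bond between the aroyl carbon C1 (on the 3-oxygenated benzene ring) and the acyclic quaternary carbon C2. The feature exploited is that C2 carries a prenyl CH2–CH= arm, which can be traced back to a vinyl group; C1–C2 then becomes the bond formed in a carbonyl allylation. In one operation a chiral-phosphoric-acid-catalysed allylboration joins 3-silyloxybenzaldehyde to an (E)-γ,γ-disubstituted allyl pinacolboronate that already contains C3 and C4, and creates the quaternary centre: the catalyst fixes the aldehyde face, the chair transition state relays it to C2, and the C1 carbinol is then oxidised away.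

Key step: step 9

Remark on labels: C1 = aroyl carbon, C2 = quaternary carbon, C3 = CH bearing the isopropenyl group, C4 = CH bearing the prenyl and 3-methylbut-3-enyl chains.

Assumption: 2-methylpent-1-en-3-yne (1) is taken as a catalogue compound. The senses of induction quoted for (−)-MIB (step 1) and (R)-TRIP (step 9) are taken by analogy with their behaviour towards simple aldehydes; if either is reversed, the enantiomeric ligand or catalyst is used.

## Route

Step 1
Reactants: 1 2-methylpent-1-en-3-yne; 2 (tert-butyldimethylsilyloxy)acetaldehyde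
Product: 5 (2S,3E)-1-((tert-butyldimethylsilyl)oxy)-3,5-dimethylhexa-3,5-dien-2-ol, via dienylzirconocene chloride 3 (not isolated), via dienyl(methyl)zinc 4 (not isolated)
Conditions: Cp2Zr(H)Cl, CH2Cl2, rt; Me2Zn, toluene, −65 °C; (−)-MIB (10 mol %), then 2, −30 °C; aq. NH4Cl
Reagents that add atoms: none
Why: Syn hydrozirconation of the internal alkyne should place Zr on the methyl-bearing carbon (E-dienyl metal), and after Zr-to-Zn transmetalation the amino-alcohol-catalysed alkenylzinc addition to the aldehyde sets the carbinol centre under ligand control, (−)-MIB being expected to give the (S)-alcohol.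

Step 2
Reactants: 5 (2S,3E)-1-((tert-butyldimethylsilyl)oxy)-3,5-dimethylhexa-3,5-dien-2-ol; 6 5-methylhex-4-enoic acid
Product: 7 (2S,3E)-1-((tert-butyldimethylsilyl)oxy)-3,5-dimethylhexa-3,5-dien-2-yl 5-methylhex-4-enoate
Conditions: DCC, DMAP (cat.), CH2Cl2, 0 °C → rt
Reagents that add atoms: none
Why: Steglich esterification acylates the secondary allylic alcohol under neutral conditions and leaves the carbinol stereocentre and the diene untouched.

Step 3
Reactants: 7 (2S,3E)-1-((tert-butyldimethylsilyl)oxy)-3,5-dimethylhexa-3,5-dien-2-yl 5-methylhex-4-enoate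
Product: 10 (2S,3S,4E)-6-((tert-butyldimethylsilyl)oxy)-4-methyl-2-(3-methylbut-2-en-1-yl)-3-(prop-1-en-2-yl)hex-4-enoic acid, via silyl ketene acetal 8 (not isolated), via trimethylsilyl ester 9 (not isolated)
Conditions: LDA, THF, −78 °C; TMSCl; −78 °C → rt (50 °C if needed); dilute aq. citric acid
Reagents that add atoms: none
Why: Ireland–Claisen rearrangement, in which kinetic enolisation in THF should give the (E)-silyl ketene acetal that rearranges through a chair with the CH2OTBS group equatorial, so the (S)-carbinol centre is transferred into C3 and C4 (anti-type relationship) and the new trisubstituted alkene is formed E.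

Step 4
Reactants: 10 (2S,3S,4E)-6-((tert-butyldimethylsilyl)oxy)-4-methyl-2-(3-methylbut-2-en-1-yl)-3-(prop-1-en-2-yl)hex-4-enoic acid
Product: 11 (2S,3S,4E)-6-((tert-butyldimethylsilyl)oxy)-4-methyl-2-(3-methylbut-2-en-1-yl)-3-(prop-1-en-2-yl)hex-4-en-1-ol
Conditions: LiAlH4, THF, 0 °C → rt; aq. NaOH work-up
Reagents that add atoms: none
Why: Hydride reduction of the carboxylic acid gives the primary alcohol and should leave the silyl ether, the isolated alkenes and both stereocentres untouched.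

Step 5
Reactants: 11 (2S,3S,4E)-6-((tert-butyldimethylsilyl)oxy)-4-methyl-2-(3-methylbut-2-en-1-yl)-3-(prop-1-en-2-yl)hex-4-en-1-ol
Product: 12 tert-butyl(((2E,4S,5S)-5-(iodomethyl)-3,8-dimethyl-4-(prop-1-en-2-yl)nona-2,7-dien-1-yl)oxy)dimethylsilane
Conditions: I2, PPh3, imidazole, CH2Cl2, 0 °C
Reagents that add atoms: iodine II
Why: Appel-type iodination converts the primary alcohol into the iodide by SN2 displacement at a carbon that is not stereogenic.

Step 6
Reactants: 12 tert-butyl(((2E,4S,5S)-5-(iodomethyl)-3,8-dimethyl-4-(prop-1-en-2-yl)nona-2,7-dien-1-yl)oxy)dimethylsilane; 13 2-methylallylmagnesium chloride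
Product: 14 tert-butyldimethyl(((2E,4S,5S)-3,8-dimethyl-5-(3-methylbut-3-en-1-yl)-4-(prop-1-en-2-yl)nona-2,7-dien-1-yl)oxy)silane
Conditions: CuI (10 mol %), THF, −20 °C → rt
Reagents that add atoms: none
Why: Copper-catalysed sp3–sp3 cross-coupling of the primary iodide with the allylic Grignard reagent installs the 3-methylbut-3-enyl chain, and no regiochemical issue arises because both termini of the 2-methylallyl unit are equivalent.

Step 7
Reactants: 14 tert-butyldimethyl(((2E,4S,5S)-3,8-dimethyl-5-(3-methylbut-3-en-1-yl)-4-(prop-1-en-2-yl)nona-2,7-dien-1-yl)oxy)silane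
Product: 15 (2E,4S,5S)-3,8-dimethyl-5-(3-methylbut-3-en-1-yl)-4-(prop-1-en-2-yl)nona-2,7-dien-1-ol
Conditions: TBAF, THF, 0 °C → rt; aq. NH4Cl
Reagents that add atoms: none
Why: Fluoride-mediated desilylation frees the primary allylic alcohol without touching the skipped diene or the stereocentres.

Step 8
Reactants: 15 (2E,4S,5S)-3,8-dimethyl-5-(3-methylbut-3-en-1-yl)-4-(prop-1-en-2-yl)nona-2,7-dien-1-ol
Product: 16 2-((2E,4S,5S)-3,8-dimethyl-5-(3-methylbut-3-en-1-yl)-4-(prop-1-en-2-yl)nona-2,7-dien-1-yl)-4,4,5,5-tetramethyl-1,3,2-dioxaborolane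
Conditions: B2pin2, Pd(MeCN)4(BF4)2 (5 mol %), DMSO/MeOH, rt
Reagents that add atoms: bis(pinacolato)diboron CC1(C)OB(OC1(C)C)B1OC(C)(C)C(C)(C)O1
Why: Palladium-catalysed borylation of the allylic alcohol proceeds through an η3-allyl palladium intermediate that is borylated at the less hindered terminus, which should give the linear (E)-allylboronate.

Step 9
Reactants: 16 2-((2E,4S,5S)-3,8-dimethyl-5-(3-methylbut-3-en-1-yl)-4-(prop-1-en-2-yl)nona-2,7-dien-1-yl)-4,4,5,5-tetramethyl-1,3,2-dioxaborolane; 17 3-((tert-butyldimethylsilyl)oxy)benzaldehyde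
Product: 19 (1S,2S,3S,4S)-1-(3-((tert-butyldimethylsilyl)oxy)phenyl)-2,7-dimethyl-4-(3-methylbut-2-en-1-yl)-3-(prop-1-en-2-yl)-2-vinyloct-7-en-1-ol, via pinacol borate ester 18 (not isolated)
Conditions: (R)-TRIP (10 mol %), 4 Å MS, toluene, −30 °C → rt; aq. NaHCO3
Reagents that add atoms: none
Why: The phosphoric acid hydrogen-bonds to a boronate oxygen and to the formyl C–H, and the γ-carbon of the allyl unit (C2) attacks the aldehyde carbon (C1) through a closed six-membered chair, the closest known reaction type being phosphoric-acid-catalysed allyl- and crotylboration of aryl aldehydes, together with additions of γ,γ-disubstituted allylboronates that give quaternary carbons. No ring is closed: the cyclic array exists only in the transition state and collapses to the acyclic borate 18, which is hydrolysed on work-up. C1 is set by the catalyst, (R)-TRIP being expected to direct attack to the Re face of the aldehyde and so give the (1S)-carbinol. C2 is set by relay, because in the chair the aryl group and the C3-bearing substituent (trans to CH2B in the E-boronate) are equatorial and the methyl group axial, so that Re-face attack fixes the (S)-configuration at C2. The step needs γ- over α-attack (guaranteed by the cyclic transition state), reaction at the aldehyde only, and control of the alkene face, which the catalyst should supply because C3 faces only a vinylic hydrogen across the double bond and exerts little bias of its own.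

Step 10
Reactants: 19 (1S,2S,3S,4S)-1-(3-((tert-butyldimethylsilyl)oxy)phenyl)-2,7-dimethyl-4-(3-methylbut-2-en-1-yl)-3-(prop-1-en-2-yl)-2-vinyloct-7-en-1-ol
Product: 20 (2S,3S,4S)-1-(3-((tert-butyldimethylsilyl)oxy)phenyl)-2,7-dimethyl-4-(3-methylbut-2-en-1-yl)-3-(prop-1-en-2-yl)-2-vinyloct-7-en-1-one
Conditions: Dess–Martin periodinane, NaHCO3, CH2Cl2, rt
Reagents that add atoms: none
Why: Dess–Martin oxidation converts the hindered benzylic alcohol into the aryl ketone and removes the relay stereocentre C1, while the quaternary α-carbon rules out epimerisation and alkene migration.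

Step 11
Reactants: 20 (2S,3S,4S)-1-(3-((tert-butyldimethylsilyl)oxy)phenyl)-2,7-dimethyl-4-(3-methylbut-2-en-1-yl)-3-(prop-1-en-2-yl)-2-vinyloct-7-en-1-one
Product: 21 (3S,4S,5S)-3-(3-((tert-butyldimethylsilyl)oxy)benzoyl)-3,8-dimethyl-5-(3-methylbut-2-en-1-yl)-4-(prop-1-en-2-yl)non-8-enal
Conditions: PdCl2(PhCN)2 (10 mol %), CuCl2·2H2O (10 mol %), AgNO2 (5 mol %), O2 (1 atm), t-BuOH/MeNO2, rt
Reagents that add atoms: dioxygen O=O
Why: Nitrite-modified, aldehyde-selective Wacker oxidation should deliver oxygen to the terminal carbon of the only monosubstituted alkene because the adjacent quaternary carbon blocks Markovnikov attack, while 1,1-disubstituted and trisubstituted alkenes are poor Wacker substrates.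

Step 12
Reactants: 21 (3S,4S,5S)-3-(3-((tert-butyldimethylsilyl)oxy)benzoyl)-3,8-dimethyl-5-(3-methylbut-2-en-1-yl)-4-(prop-1-en-2-yl)non-8-enal
Product: 22 (2S,3S,4S)-1-(3-((tert-butyldimethylsilyl)oxy)phenyl)-2,7-dimethyl-2,4-bis(3-methylbut-2-en-1-yl)-3-(prop-1-en-2-yl)oct-7-en-1-one
Conditions: i-PrPPh3I, n-BuLi, THF, 0 °C; then 21, −78 °C → rt
Reagents that add atoms: isopropyltriphenylphosphonium iodide CC(C)[P+](c1ccccc1)(c1ccccc1)c1ccccc1.[I-]
Why: Wittig olefination with the non-stabilised isopropylidene ylide turns the unhindered aldehyde into the prenyl group, the neopentyl, non-enolisable aryl ketone being too hindered to compete.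

Step 13
Reactants: 22 (2S,3S,4S)-1-(3-((tert-butyldimethylsilyl)oxy)phenyl)-2,7-dimethyl-2,4-bis(3-methylbut-2-en-1-yl)-3-(prop-1-en-2-yl)oct-7-en-1-one
Product: 23 (2S,3S,4S)-1-(3-hydroxyphenyl)-2,7-dimethyl-2,4-bis(3-methylbut-2-en-1-yl)-3-(prop-1-en-2-yl)oct-7-en-1-one
Conditions: TBAF, THF, 0 °C; aq. NH4Cl
Reagents that add atoms: none
Why: Fluoride-mediated cleavage of the aryl silyl ether liberates the phenol, and since the ketone has no α-hydrogen the stereocentres are safe under the basic conditions.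

## Compound list

1 | 2-methylpent-1-en-3-yne | CC#CC(C)=C | starting material
2 | (tert-butyldimethylsilyloxy)acetaldehyde | O=CCO[Si](C)(C)C(C)(C)C | starting material
3 | chlorobis(cyclopentadienyl)[(2E)-4-methylpenta-2,4-dien-2-yl]zirconium | C=C(C)/C=C(\C)[Zr](Cl)(C1C=CC=C1)C1C=CC=C1 | intermediate
4 | methyl[(2E)-4-methylpenta-2,4-dien-2-yl]zinc | C=C(C)/C=C(\C)[Zn]C | intermediate
5 | (2S,3E)-1-((tert-butyldimethylsilyl)oxy)-3,5-dimethylhexa-3,5-dien-2-ol | C=C(C)/C=C(\C)[C@H](O)CO[Si](C)(C)C(C)(C)C | intermediate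
6 | 5-methylhex-4-enoic acid | CC(C)=CCCC(=O)O | starting material
7 | (2S,3E)-1-((tert-butyldimethylsilyl)oxy)-3,5-dimethylhexa-3,5-dien-2-yl 5-methylhex-4-enoate | C=C(C)/C=C(\C)[C@H](OC(=O)CCC=C(C)C)CO[Si](C)(C)C(C)(C)C | intermediate
8 | (E)-trimethylsilyl ketene acetal of ester 7 (prenyl-bearing carbon cis to the allylic oxygen) | C=C(C)/C=C(\C)[C@H](O/C(O[Si](C)(C)C)=C\CC=C(C)C)CO[Si](C)(C)C(C)(C)C | intermediate
9 | trimethylsilyl ester of acid 10 | C[Si](C)(C)OC(=O)[C@@H](CC=C(C)C)[C@@H](C(C)=C)/C(C)=C/CO[Si](C)(C)C(C)(C)C | intermediate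
10 | (2S,3S,4E)-6-((tert-butyldimethylsilyl)oxy)-4-methyl-2-(3-methylbut-2-en-1-yl)-3-(prop-1-en-2-yl)hex-4-enoic acid | OC(=O)[C@@H](CC=C(C)C)[C@@H](C(C)=C)/C(C)=C/CO[Si](C)(C)C(C)(C)C | intermediate
11 | (2S,3S,4E)-6-((tert-butyldimethylsilyl)oxy)-4-methyl-2-(3-methylbut-2-en-1-yl)-3-(prop-1-en-2-yl)hex-4-en-1-ol | OC[C@@H](CC=C(C)C)[C@@H](C(C)=C)/C(C)=C/CO[Si](C)(C)C(C)(C)C | intermediate
12 | tert-butyl(((2E,4S,5S)-5-(iodomethyl)-3,8-dimethyl-4-(prop-1-en-2-yl)nona-2,7-dien-1-yl)oxy)dimethylsilane | IC[C@@H](CC=C(C)C)[C@@H](C(C)=C)/C(C)=C/CO[Si](C)(C)C(C)(C)C | intermediate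
13 | 2-methylallylmagnesium chloride | C=C(C)C[Mg]Cl | starting material
14 | tert-butyldimethyl(((2E,4S,5S)-3,8-dimethyl-5-(3-methylbut-3-en-1-yl)-4-(prop-1-en-2-yl)nona-2,7-dien-1-yl)oxy)silane | C=C(C)CC[C@@H](CC=C(C)C)[C@@H](C(C)=C)/C(C)=C/CO[Si](C)(C)C(C)(C)C | intermediate
15 | (2E,4S,5S)-3,8-dimethyl-5-(3-methylbut-3-en-1-yl)-4-(prop-1-en-2-yl)nona-2,7-dien-1-ol | C=C(C)CC[C@@H](CC=C(C)C)[C@@H](C(C)=C)/C(C)=C/CO | intermediate
16 | 2-((2E,4S,5S)-3,8-dimethyl-5-(3-methylbut-3-en-1-yl)-4-(prop-1-en-2-yl)nona-2,7-dien-1-yl)-4,4,5,5-tetramethyl-1,3,2-dioxaborolane | C=C(C)CC[C@@H](CC=C(C)C)[C@@H](C(C)=C)/C(C)=C/CB1OC(C)(C)C(C)(C)O1 | intermediate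
17 | 3-((tert-butyldimethylsilyl)oxy)benzaldehyde | O=Cc1cccc(O[Si](C)(C)C(C)(C)C)c1 | starting material
18 | pinacol borate ester of alcohol 19 | C=C(C)CC[C@@H](CC=C(C)C)[C@@H](C(C)=C)[C@](C)(C=C)[C@@H](OB1OC(C)(C)C(C)(C)O1)c1cccc(O[Si](C)(C)C(C)(C)C)c1 | intermediate
19 | (1S,2S,3S,4S)-1-(3-((tert-butyldimethylsilyl)oxy)phenyl)-2,7-dimethyl-4-(3-methylbut-2-en-1-yl)-3-(prop-1-en-2-yl)-2-vinyloct-7-en-1-ol | C=C(C)CC[C@@H](CC=C(C)C)[C@@H](C(C)=C)[C@](C)(C=C)[C@@H](O)c1cccc(O[Si](C)(C)C(C)(C)C)c1 | intermediate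
20 | (2S,3S,4S)-1-(3-((tert-butyldimethylsilyl)oxy)phenyl)-2,7-dimethyl-4-(3-methylbut-2-en-1-yl)-3-(prop-1-en-2-yl)-2-vinyloct-7-en-1-one | C=C(C)CC[C@@H](CC=C(C)C)[C@@H](C(C)=C)[C@](C)(C=C)C(=O)c1cccc(O[Si](C)(C)C(C)(C)C)c1 | intermediate
21 | (3S,4S,5S)-3-(3-((tert-butyldimethylsilyl)oxy)benzoyl)-3,8-dimethyl-5-(3-methylbut-2-en-1-yl)-4-(prop-1-en-2-yl)non-8-enal | C=C(C)CC[C@@H](CC=C(C)C)[C@@H](C(C)=C)[C@](C)(CC=O)C(=O)c1cccc(O[Si](C)(C)C(C)(C)C)c1 | intermediate
22 | (2S,3S,4S)-1-(3-((tert-butyldimethylsilyl)oxy)phenyl)-2,7-dimethyl-2,4-bis(3-methylbut-2-en-1-yl)-3-(prop-1-en-2-yl)oct-7-en-1-one | C=C(C)CC[C@@H](CC=C(C)C)[C@@H](C(C)=C)[C@](C)(CC=C(C)C)C(=O)c1cccc(O[Si](C)(C)C(C)(C)C)c1 | intermediate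
23 | (2S,3S,4S)-1-(3-hydroxyphenyl)-2,7-dimethyl-2,4-bis(3-methylbut-2-en-1-yl)-3-(prop-1-en-2-yl)oct-7-en-1-one | C=C(C)CC[C@@H](CC=C(C)C)[C@@H](C(=C)C)[C@](C)(CC=C(C)C)C(=O)c1cccc(O)c1 | target

## Step count and risks

Total step count: 13. Longest linear sequence: 13 steps (1 and 2 to 23); aldehyde 17 enters at step 9.

Steps most likely to fail:

1. Step 9 (key step). The very hindered boronate may add slowly. The catalyst may fail to override a mismatched preference of the C3 stereocentre for one alkene face. Any loss of E-geometry during the borylation of step 8 would be translated directly into the C2 epimer. Fallback, setting out from allylic alcohol 15 and coming back at ketone 20: 3-hydroxyphenylacetic acid is bis-silylated (TBSCl, imidazole, DMF) to tert-butyldimethylsilyl 2-(3-((tert-butyldimethylsilyl)oxy)phenyl)acetate F1. Its silyl ester is cleaved (K2CO3, aqueous MeOH) to 2-(3-((tert-butyldimethylsilyl)oxy)phenyl)acetic acid F2. F2 is esterified with 15 (DCC, DMAP) to the allylic arylacetate F3. An Ireland–Claisen rearrangement (LiHMDS, TMSCl, THF, −78 °C → reflux) then forms the C1–C2 bond intramolecularly through a chair and gives the rearranged acid F4, as a mixture at the benzylic carbon and with C2 set under substrate control. Oxidative decarboxylation of the dianion (LDA, 2.2 equiv, THF; O2) gives 20.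

2. Step 11. Oxygen may be delivered partly to the internal carbon (methyl ketone formation), palladium hydride may migrate the 1,1-disubstituted alkenes, or the neopentyl vinyl group may react too slowly. Fallback, setting out from alcohol 19 and coming back at keto aldehyde 21: rhodium-catalysed hydroboration of the monosubstituted alkene (catecholborane, RhCl(PPh3)3, THF; then NaBO3) gives the 1,4-diol F5. Double Dess–Martin oxidation converts both carbinols and gives 21.

3. Step 1. Ligand control may be weak with the α-silyloxy aldehyde, giving low enantiomeric purity that would be carried through the whole route. Fallback, setting out from 1 and 2 and coming back at 5: the same hydrozirconation and zinc addition without chiral ligand give the racemic dienol F6. Oxidation (MnO2, CH2Cl2) gives the dienone F7. CBS reduction ((S)-Me-CBS, catecholborane, toluene, −78 °C), with the alkenyl group acting as the large substituent, should give 5.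

Further compounds
F1 | step 9 | tert-butyldimethylsilyl 2-(3-((tert-butyldimethylsilyl)oxy)phenyl)acetate | CC(C)(C)[Si](C)(C)OC(=O)Cc1cccc(O[Si](C)(C)C(C)(C)C)c1
F2 | step 9 | 2-(3-((tert-butyldimethylsilyl)oxy)phenyl)acetic acid | OC(=O)Cc1cccc(O[Si](C)(C)C(C)(C)C)c1
F3 | step 9 | (2E,4S,5S)-3,8-dimethyl-5-(3-methylbut-3-en-1-yl)-4-(prop-1-en-2-yl)nona-2,7-dien-1-yl 2-(3-((tert-butyldimethylsilyl)oxy)phenyl)acetate | C=C(C)CC[C@@H](CC=C(C)C)[C@@H](C(C)=C)/C(C)=C/COC(=O)Cc1cccc(O[Si](C)(C)C(C)(C)C)c1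
F4 | step 9 | (3S,4S,5S)-2-(3-((tert-butyldimethylsilyl)oxy)phenyl)-3,8-dimethyl-5-(3-methylbut-2-en-1-yl)-4-(prop-1-en-2-yl)-3-vinylnon-8-enoic acid (both C2 epimers) | C=C(C)CC[C@@H](CC=C(C)C)[C@@H](C(C)=C)[C@](C)(C=C)C(C(=O)O)c1cccc(O[Si](C)(C)C(C)(C)C)c1
F5 | step 11 | (1R,2S,3S,4S)-1-(3-((tert-butyldimethylsilyl)oxy)phenyl)-2-(2-hydroxyethyl)-2,7-dimethyl-4-(3-methylbut-2-en-1-yl)-3-(prop-1-en-2-yl)oct-7-en-1-ol | C=C(C)CC[C@@H](CC=C(C)C)[C@@H](C(C)=C)[C@](C)(CCO)[C@@H](O)c1cccc(O[Si](C)(C)C(C)(C)C)c1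
F6 | step 1 | rac-(E)-1-((tert-butyldimethylsilyl)oxy)-3,5-dimethylhexa-3,5-dien-2-ol | C=C(C)/C=C(\C)C(O)CO[Si](C)(C)C(C)(C)C
F7 | step 1 | (E)-1-((tert-butyldimethylsilyl)oxy)-3,5-dimethylhexa-3,5-dien-2-one | C=C(C)/C=C(\C)C(=O)CO[Si](C)(C)C(C)(C)C
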